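## Retrosynthetic overview

1. The last bond made is butenolide C3(α)–vinyl, by Suzuki coupling of an East epoxy-vinylboronate with a West polyene that carries a 3-bromo-5-ylidenebutenolide. Before that, a Horner–Wadsworth–Emmons (HWE) olefination joins a West acetylenic C15 phosphonate to a bromobutenolide trienal.
2. The key disconnection is butenolide C4(β)–C5(γ). A 1,1-diborylalkene acts as a masked acyl anion: one C–B bond is the nucleophile and the other is the latent C–O. It attacks the β-carbon of (E)-2,3-dibromoacrylic acid. Oxidation of the remaining C–B bond and lactonisation then give the Z-ylidenebutenolide.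
3. Both cyclohexane end groups come from (−)-actinol through one common acetoxy enol triflate. West uses a Sonogashira coupling. East uses carbonylation, DIBAL-H, Sharpless epoxidation, oxidation and boron-Wittig olefination.
4. Ring order: the carbocycles are bought, the epoxide is formed in step 7, and the butenolide is formed in step 13.

Assumption: the SMILES is natural (3S,5R,6S,3'R)-pyrrhoxanthin with an all-E chain and a Z-ylidenebutenolide. All compounds marked "starting material" are taken as catalogue items. Butenolide numbering is C2 = C=O, C3 = α, C4 = β, C5 = γ.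

## Route

Step 1
Reactants: 1 (4R,6R)-4-hydroxy-2,2,6-trimethylcyclohexanone [(−)-actinol]
Product: 2 (1R,3R)-3,5,5-trimethyl-4-oxocyclohexyl acetate
Conditions: Ac2O, DMAP (cat.), pyridine, rt
Reagents that add atoms: acetic anhydride CC(=O)OC(C)=O
Why: DMAP-catalysed O-acylation of the only hydroxyl leaves the carbinol centre untouched, and this centre becomes both 3'R (West) and 3S (East).

Step 2
Reactants: 2 (1R,3R)-3,5,5-trimethyl-4-oxocyclohexyl acetate
Product: 3 (R)-4-acetoxy-2,6,6-trimethylcyclohex-1-en-1-yl trifluoromethanesulfonate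
Conditions: Tf2O (1.3 equiv), 2,6-di-tert-butyl-4-methylpyridine (1.5 equiv), CH2Cl2, 0 °C → rt
Reagents that add atoms: triflic anhydride O=S(=O)(OS(=O)(=O)C(F)(F)F)C(F)(F)F
Why: Enol triflate formation under Stang-type conditions (O-triflation, then loss of the only α-H) needs no strong base, so the acetate survives, and the C6 stereocentre is erased on purpose.

Step 3
Reactants: 4 (E)-3-methylpent-2-en-4-yn-1-ol
Product: 5 diethyl [(2E)-3-methylpent-2-en-4-yn-1-yl]phosphonate
Conditions: P(OEt)3 (3 equiv), ZnI2 (1.5 equiv), THF, reflux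
Reagents that add atoms: triethyl phosphite CCOP(OCC)OCC
Why: This ZnI2-mediated one-flask Michaelis–Arbuzov reaction of the primary allylic alcohol is run on the cheap enynol, so that any Z isomer can be removed by chromatography.

Step 4
Reactants: 3 (R)-4-acetoxy-2,6,6-trimethylcyclohex-1-en-1-yl triflate; 5 diethyl [(2E)-3-methylpent-2-en-4-yn-1-yl]phosphonate
Product: 6 (R)-4-[(3E)-5-(diethoxyphosphoryl)-3-methylpent-3-en-1-yn-1-yl]-3,5,5-trimethylcyclohex-3-en-1-yl acetate
Conditions: Pd(PPh3)4 (5 mol %), CuI (10 mol %), Et3N, DMF, 60 °C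
Reagents that add atoms: none
Why: Sonogashira coupling of the tetrasubstituted enol triflate with the terminal alkyne makes the ring–C≡C bond under conditions that spare the acetate, the phosphonate and the E-alkene.

Step 5
Reactants: 3 (R)-4-acetoxy-2,6,6-trimethylcyclohex-1-en-1-yl triflate
Product: 7 methyl (R)-4-acetoxy-2,6,6-trimethylcyclohex-1-ene-1-carboxylate
Conditions: Pd(OAc)2 (5 mol %), PPh3, CO (1 atm), Et3N, MeOH/DMF, 60 °C
Reagents that add atoms: carbon monoxide [C-]#[O+]; methanol CO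
Why: Pd-catalysed alkoxycarbonylation of the enol triflate installs C7, and partial methanolysis of the acetate is harmless because step 6 removes it anyway.

Step 6
Reactants: 7 methyl (R)-4-acetoxy-2,6,6-trimethylcyclohex-1-ene-1-carboxylate
Product: 8 (R)-4-(hydroxymethyl)-3,5,5-trimethylcyclohex-3-en-1-ol
Conditions: DIBAL-H (5 equiv), CH2Cl2, −78 → 0 °C; Rochelle salt
Reagents that add atoms: none
Why: Exhaustive DIBAL-H ester reduction gives the allylic alcohol and frees the ring hydroxyl in one operation without touching the stereocentre.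

Step 7
Reactants: 8 (R)-4-(hydroxymethyl)-3,5,5-trimethylcyclohex-3-en-1-ol
Product: 9 (1R,4S,6R)-1-(hydroxymethyl)-2,2,6-trimethyl-7-oxabicyclo[4.1.0]heptan-4-ol (epoxide anti to the 4-OH)
Conditions: Ti(OiPr)4 (0.3 equiv), D-(−)-DET (0.36 equiv), t-BuOOH, 4 Å MS, CH2Cl2, −20 °C
Reagents that add atoms: tert-butyl hydroperoxide CC(C)(C)OO
Why: In this Sharpless asymmetric epoxidation the allylic OH binds titanium and D-(−)-DET delivers oxygen to the face anti to the ring OH, which sets both epoxide centres (5R,6S in carotenoid numbering) by reagent control.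

Step 8
Reactants: 9 (1R,4S,6R)-1-(hydroxymethyl)-2,2,6-trimethyl-7-oxabicyclo[4.1.0]heptan-4-ol
Product: 10 (1S,4S,6R)-4-hydroxy-2,2,6-trimethyl-7-oxabicyclo[4.1.0]heptane-1-carbaldehyde
Conditions: TEMPO (10 mol %), PhI(OAc)2 (1.1 equiv), CH2Cl2, rt
Reagents that add atoms: none
Why: TEMPO/oxoammonium oxidation prefers the primary over the secondary alcohol and tolerates the epoxide, and the aldehyde has no α-H so nothing can epimerise.

Step 9
Reactants: 10 (1S,4S,6R)-4-hydroxy-2,2,6-trimethyl-7-oxabicyclo[4.1.0]heptane-1-carbaldehyde; 11 bis(pinacolboryl)methane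
Product: 13 2-[(E)-2-[(1S,4S,6R)-4-hydroxy-2,2,6-trimethyl-7-oxabicyclo[4.1.0]heptan-1-yl]ethenyl]-4,4,5,5-tetramethyl-1,3,2-dioxaborolane, via lithiated bis(pinacolboryl)methane 12 (not isolated)
Conditions: 11 (2.3 equiv), LiTMP (2.3 equiv), THF, 0 °C; then 10, −78 °C → rt
Reagents that add atoms: none
Why: In this boron-Wittig olefination the α-boryl carbanion adds to the aldehyde and syn B–O elimination gives the E-vinylboronate, with E enforced by the quaternary neighbour and the excess reagent covering the free OH.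

Step 10
Reactants: 14 (E)-4,4-dimethoxybut-2-enal (fumaraldehyde mono(dimethyl acetal)); 15 2-(triphenylphosphoranylidene)propanal
Product: 16 (2E,4E)-6,6-dimethoxy-2-methylhexa-2,4-dienal
Conditions: toluene, 80 °C
Reagents that add atoms: none
Why: Wittig reaction with a stabilised ylide gives the E-trisubstituted enal, which is less reactive than 14 and therefore does not react a second time.

Step 11
Reactants: 16 (2E,4E)-6,6-dimethoxy-2-methylhexa-2,4-dienal; 17 tris(pinacolboryl)methane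
Product: 19 2,2'-[(3E,5E)-7,7-dimethoxy-3-methylhepta-1,3,5-triene-1,1-diyl]bis(4,4,5,5-tetramethyl-1,3,2-dioxaborolane), via lithiated tris(pinacolboryl)methane 18 (not isolated)
Conditions: 17 (1.2 equiv), LiTMP (1.2 equiv), THF, 0 °C; then 16, −78 °C → rt
Reagents that add atoms: none
Why: Boron-Wittig (Matteson-type) 1,2-addition of the triborylmethide followed by B–O elimination turns the aldehyde into the 1,1-diborylalkene and adds the future C5.

Step 12
Reactants: 20 propiolic acid
Product: 21 (E)-2,3-dibromoacrylic acid (β-Br cis to CO2H)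
Conditions: Br2 (1.0 equiv), CH2Cl2, 0 °C → rt, dark; recrystallise
Reagents that add atoms: bromine BrBr
Why: Ionic anti electrophilic addition of bromine to the alkyne gives the E-dibromide, whose β-bromine lies cis to the carboxyl group as the later lactonisation requires.

Step 13 (key step)
Reactants: 19 1,1-diboryl triene acetal; 21 (E)-2,3-dibromoacrylic acid
Product: 25 (2E,4E)-6-[(2Z)-4-bromo-5-oxofuran-2(5H)-ylidene]-5-methylhexa-2,4-dienal, via boryl tetraenoic acid 22 (not isolated), via enol borate 23 (not isolated), via bromobutenolide acetal 24 (not isolated)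
Conditions: i) Pd(dppf)Cl2 (5 mol %), K3PO4 (4 equiv, anhydrous), THF/DMF, 40 °C; ii) Me3NO (1.5 equiv), rt; iii) Ac2O (4 equiv), 0 °C → rt; iv) 1 M HCl, THF, rt
Reagents that add atoms: trimethylamine N-oxide C[N+](C)(C)[O-]; water O
Why: Proposed new method: the C(Bpin)2 carbon is a masked acyl anion whose less hindered boryl group (trans to the chain) couples by Suzuki–Miyaura reaction with the more reactive β-C–Br of 21 and so joins two normally electrophilic carbons (a latent ketone carbon and an acrylate β-carbon), Me3NO then converts the remaining C–B into C–O with retention, the mixed anhydride formed with Ac2O is closed by that enol oxygen so that O ends up cis to the chain (Z, also the thermodynamic isomer should the enol ketonise), and aqueous acid unmasks the aldehyde, the closest known reaction types being stereoselective mono-coupling of 1,1-diborylalkenes, β-selective coupling of 2,3-dibromoacrylates, alkenylboronate-to-enol-borate oxidation and Ac2O cyclodehydration of 4-oxo-2-enoic acids.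

Step 14
Reactants: 6 West C15 phosphonate; 25 bromobutenolide trienal
Product: 27 (R)-4-[(3E,5E,7E,9E)-11-[(2Z)-4-bromo-5-oxofuran-2(5H)-ylidene]-3,10-dimethylundeca-3,5,7,9-tetraen-1-yn-1-yl]-3,5,5-trimethylcyclohex-3-en-1-yl acetate, via sodium phosphonate carbanion 26 (not isolated)
Conditions: NaHMDS (1.0 equiv), THF, −78 °C; then 25, −78 → 0 °C, dark
Reagents that add atoms: none
Why: HWE olefination of the allylic phosphonate anion (more acidic than the acetate) with the aldehyde, the most electrophilic site of 25, gives the new disubstituted alkene E-selectively at low temperature.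

Step 15
Reactants: 27 bromobutenolide polyene; 13 East (E)-vinylboronate
Product: 28 pyrrhoxanthin (target)
Conditions: Pd(OAc)2 (5 mol %), SPhos (10 mol %), K3PO4 (3 equiv), THF/H2O 10:1, rt, dark
Reagents that add atoms: none
Why: Suzuki–Miyaura coupling at the activated α-bromobutenolide proceeds with retention of both alkene geometries at room temperature and tolerates the free OH, epoxide, acetate and lactone, so no deprotection follows.

## Compound list

1 | (4R,6R)-4-hydroxy-2,2,6-trimethylcyclohexanone, (−)-actinol | O[C@@H]1C[C@@H](C)C(=O)C(C)(C)C1 | starting material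
2 | (1R,3R)-3,5,5-trimethyl-4-oxocyclohexyl acetate | CC(=O)O[C@@H]1C[C@@H](C)C(=O)C(C)(C)C1 | intermediate
3 | (R)-4-acetoxy-2,6,6-trimethylcyclohex-1-en-1-yl triflate | CC(=O)O[C@@H]1CC(C)=C(OS(=O)(=O)C(F)(F)F)C(C)(C)C1 | intermediate
4 | (E)-3-methylpent-2-en-4-yn-1-ol | C#C/C(C)=C/CO | starting material
5 | diethyl [(2E)-3-methylpent-2-en-4-yn-1-yl]phosphonate | C#C/C(C)=C/CP(=O)(OCC)OCC | intermediate
6 | (R)-4-[(3E)-5-(diethoxyphosphoryl)-3-methylpent-3-en-1-yn-1-yl]-3,5,5-trimethylcyclohex-3-en-1-yl acetate | CC(=O)O[C@@H]1CC(C)=C(C#C/C(C)=C/CP(=O)(OCC)OCC)C(C)(C)C1 | intermediate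
7 | methyl (R)-4-acetoxy-2,6,6-trimethylcyclohex-1-ene-1-carboxylate | CC(=O)O[C@@H]1CC(C)=C(C(=O)OC)C(C)(C)C1 | intermediate
8 | (R)-4-(hydroxymethyl)-3,5,5-trimethylcyclohex-3-en-1-ol | O[C@@H]1CC(C)=C(CO)C(C)(C)C1 | intermediate
9 | (1R,4S,6R)-1-(hydroxymethyl)-2,2,6-trimethyl-7-oxabicyclo[4.1.0]heptan-4-ol | OC[C@@]12O[C@]1(C)C[C@@H](O)CC2(C)C | intermediate
10 | (1S,4S,6R)-4-hydroxy-2,2,6-trimethyl-7-oxabicyclo[4.1.0]heptane-1-carbaldehyde | O=C[C@@]12O[C@]1(C)C[C@@H](O)CC2(C)C | intermediate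
11 | bis(pinacolboryl)methane | CC1(C)OB(CB2OC(C)(C)C(C)(C)O2)OC1(C)C | starting material
12 | lithiated bis(pinacolboryl)methane | [Li]C(B1OC(C)(C)C(C)(C)O1)B1OC(C)(C)C(C)(C)O1 | intermediate
13 | 2-[(E)-2-[(1S,4S,6R)-4-hydroxy-2,2,6-trimethyl-7-oxabicyclo[4.1.0]heptan-1-yl]ethenyl]-4,4,5,5-tetramethyl-1,3,2-dioxaborolane | CC1(C)OB(/C=C/[C@@]23O[C@]2(C)C[C@@H](O)CC3(C)C)OC1(C)C | intermediate
14 | (E)-4,4-dimethoxybut-2-enal | COC(OC)/C=C/C=O | starting material
15 | 2-(triphenylphosphoranylidene)propanal | CC(C=O)=P(c1ccccc1)(c1ccccc1)c1ccccc1 | starting material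
16 | (2E,4E)-6,6-dimethoxy-2-methylhexa-2,4-dienal | COC(OC)/C=C/C=C(C)/C=O | intermediate
17 | tris(pinacolboryl)methane | CC1(C)OB(OC1(C)C)C(B1OC(C)(C)C(C)(C)O1)B1OC(C)(C)C(C)(C)O1 | starting material
18 | lithiated tris(pinacolboryl)methane | [Li]C(B1OC(C)(C)C(C)(C)O1)(B1OC(C)(C)C(C)(C)O1)B1OC(C)(C)C(C)(C)O1 | intermediate
19 | 2,2'-[(3E,5E)-7,7-dimethoxy-3-methylhepta-1,3,5-triene-1,1-diyl]bis(4,4,5,5-tetramethyl-1,3,2-dioxaborolane) | COC(OC)/C=C/C=C(C)/C=C(B1OC(C)(C)C(C)(C)O1)B1OC(C)(C)C(C)(C)O1 | intermediate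
20 | propiolic acid | C#CC(=O)O | starting material
21 | (E)-2,3-dibromoacrylic acid | OC(=O)/C(Br)=C\Br | intermediate
22 | (2E,4E,6E,8E)-2-bromo-10,10-dimethoxy-6-methyl-4-(pinacolboryl)deca-2,4,6,8-tetraenoic acid (potassium salt in the flask; boryl cis to the chain) | OC(=O)/C(Br)=C\C(B1OC(C)(C)C(C)(C)O1)=C\C(C)=C\C=C\C(OC)OC | intermediate
23 | (2E,4Z,6E,8E)-2-bromo-10,10-dimethoxy-6-methyl-4-(pinacolboryloxy)deca-2,4,6,8-tetraenoic acid (enol borate) | OC(=O)/C(Br)=C\C(OB1OC(C)(C)C(C)(C)O1)=C\C(C)=C\C=C\C(OC)OC | intermediate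
24 | (5Z)-3-bromo-5-[(2E,4E)-6,6-dimethoxy-2-methylhexa-2,4-dien-1-ylidene]furan-2(5H)-one | COC(OC)/C=C/C=C(C)/C=C1C=C(Br)C(=O)O/1 | intermediate
25 | (2E,4E)-6-[(2Z)-4-bromo-5-oxofuran-2(5H)-ylidene]-5-methylhexa-2,4-dienal | O=C/C=C/C=C(C)/C=C1C=C(Br)C(=O)O/1 | intermediate
26 | sodium carbanion of phosphonate 6 | CC(=O)O[C@@H]1CC(C)=C(C#C/C(C)=C/[CH-]P(=O)(OCC)OCC)C(C)(C)C1.[Na+] | intermediate
27 | (R)-4-[(3E,5E,7E,9E)-11-[(2Z)-4-bromo-5-oxofuran-2(5H)-ylidene]-3,10-dimethylundeca-3,5,7,9-tetraen-1-yn-1-yl]-3,5,5-trimethylcyclohex-3-en-1-yl acetate | CC(=O)O[C@@H]1CC(C)=C(C#C/C(C)=C/C=C/C=C/C=C(C)/C=C2C=C(Br)C(=O)O/2)C(C)(C)C1 | intermediate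
28 | pyrrhoxanthin, (3S,5R,6S,3'R) | CC(=O)O[C@@H]1CC(C)=C(C#C/C(C)=C/C=C/C=C/C=C(C)/C=C2C=C(/C=C/[C@@]34O[C@]3(C)C[C@@H](O)CC4(C)C)C(=O)O/2)C(C)(C)C1 | target

## Counts and risks

Total step count: 15.
Longest linear sequence: 8 steps (1, 2, 5, 6, 7, 8, 9, 15).

**Step 13.** The risks are mono- versus double coupling, survival of the α-bromide, and a four-stage telescoped sequence. The fallback leaves boron chemistry and lets a terminal alkyne carbon serve as the latent acyl carbon. It sets out from 16. Ohira–Bestmann homologation (dimethyl (1-diazo-2-oxopropyl)phosphonate, K2CO3, MeOH) gives (3E,5E)-7,7-dimethoxy-3-methylhepta-3,5-dien-1-yne F1. Pd/Cu coupling of this alkyne with 21 (PdCl2(PPh3)2, CuI, Et3N, MeCN, rt) gives (2E,6E,8E)-2-bromo-10,10-dimethoxy-6-methyldeca-2,6,8-trien-4-ynoic acid F2. That acid closes in the same flask by anti 5-exo-dig oxymetalation. The fallback comes back to the route at 24, which is hydrolysed to 25 as in stage iv.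

**Step 14.** The risks are a strong base next to a bromo-ylidenebutenolide, and E/Z drift of the enyne-conjugated carbanion. The fallback replaces the pre-formed phosphorus carbanion by a sulfone olefination run in Barbier mode. It sets out from 3 and 4.
- Direct Sonogashira coupling gives (R)-4-[(3E)-5-hydroxy-3-methylpent-3-en-1-yn-1-yl]-3,5,5-trimethylcyclohex-3-en-1-yl acetate F3.
- Mitsunobu thioetherification (1-phenyl-1H-tetrazole-5-thiol, DIAD, PPh3; an SN2 process, so no allyl cation forms) gives (R)-3,5,5-trimethyl-4-[(3E)-3-methyl-5-[(1-phenyl-1H-tetrazol-5-yl)sulfanyl]pent-3-en-1-yn-1-yl]cyclohex-3-en-1-yl acetate F4.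
- Mo(VI)/H2O2 oxidation gives (R)-3,5,5-trimethyl-4-[(3E)-3-methyl-5-[(1-phenyl-1H-tetrazol-5-yl)sulfonyl]pent-3-en-1-yn-1-yl]cyclohex-3-en-1-yl acetate F5.
- KHMDS is added to a −78 °C mixture of this sulfone and 25 (Julia–Kocienski olefination), so the anion is trapped as it forms.

The fallback comes back to the route at 27.

**Step 15.** The risk is aqueous phosphate acting on a base-labile enol lactone and acetate in a light-sensitive polyene. The fallback is a base-free tin coupling and sets out from 10. Ohira–Bestmann homologation gives (1R,4S,6R)-1-ethynyl-2,2,6-trimethyl-7-oxabicyclo[4.1.0]heptan-4-ol F6. Pd-catalysed syn hydrostannation (Bu3SnH, PdCl2(PPh3)2, THF, 0 °C; tin goes to the unhindered terminus) gives (1S,4S,6R)-2,2,6-trimethyl-1-[(E)-2-(tributylstannyl)ethenyl]-7-oxabicyclo[4.1.0]heptan-4-ol F7. Stille coupling with 27 (Pd2(dba)3, AsPh3, DMF, rt, dark) comes back to the route at 28.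

## Further compounds

F1 | step 13 | (3E,5E)-7,7-dimethoxy-3-methylhepta-3,5-dien-1-yne | C#C/C(C)=C/C=C/C(OC)OC
F2 | step 13 | (2E,6E,8E)-2-bromo-10,10-dimethoxy-6-methyldeca-2,6,8-trien-4-ynoic acid | OC(=O)/C(Br)=C\C#C/C(C)=C/C=C/C(OC)OC
F3 | step 14 | (R)-4-[(3E)-5-hydroxy-3-methylpent-3-en-1-yn-1-yl]-3,5,5-trimethylcyclohex-3-en-1-yl acetate | CC(=O)O[C@@H]1CC(C)=C(C#C/C(C)=C/CO)C(C)(C)C1
F4 | step 14 | (R)-3,5,5-trimethyl-4-[(3E)-3-methyl-5-[(1-phenyl-1H-tetrazol-5-yl)sulfanyl]pent-3-en-1-yn-1-yl]cyclohex-3-en-1-yl acetate | CC(=O)O[C@@H]1CC(C)=C(C#C/C(C)=C/CSc2nnnn2-c2ccccc2)C(C)(C)C1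
F5 | step 14 | (R)-3,5,5-trimethyl-4-[(3E)-3-methyl-5-[(1-phenyl-1H-tetrazol-5-yl)sulfonyl]pent-3-en-1-yn-1-yl]cyclohex-3-en-1-yl acetate | CC(=O)O[C@@H]1CC(C)=C(C#C/C(C)=C/CS(=O)(=O)c2nnnn2-c2ccccc2)C(C)(C)C1
F6 | step 15 | (1R,4S,6R)-1-ethynyl-2,2,6-trimethyl-7-oxabicyclo[4.1.0]heptan-4-ol | C#C[C@@]12O[C@]1(C)C[C@@H](O)CC2(C)C
F7 | step 15 | (1S,4S,6R)-2,2,6-trimethyl-1-[(E)-2-(tributylstannyl)ethenyl]-7-oxabicyclo[4.1.0]heptan-4-ol | CCCC[Sn](CCCC)(CCCC)/C=C/[C@@]12O[C@]1(C)C[C@@H](O)CC2(C)C
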